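**Retrosynthetic overview**

1. Target 37 ⇐ (desilylation) 36 ⇐ one-pot union of three building blocks at the two sp2–sp2 single bonds C12′–C13′ and C12–C13: ring-half iodide 28 (C21) + boryl dienyne 32 (C8) + acyclic-half iodide 13 (C21).
2. Enabling feature: the tail-to-tail triene core C13(Me)=C14–C15=C15′–C14′=C13′(Me) is pseudo-C2-symmetric, and each of its methyl-bearing sp2 ends is tied by a single bond to the (E)-CH=CH terminus of a C21 half (acyclic carbinol end; cyclohexene-ring end). One C8 linchpin with boron at one end and a hydrozirconation-ready MeC≡C at the other therefore serves both junctions, and both halves are made as (E)-1-iodopolyenes by the same end game.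
3. 13 ⇐ two C5 Horner–Wadsworth–Emmons homologations and Takai iodo-olefination of aldehyde 6 ⇐ diol 3 ⇐ Sharpless epoxide of prenol opened by an allyl cuprate (sets C2).
4. 28 ⇐ the same homologation of ring aldehyde 24 ⇐ Still–Wittig [2,3] shift (sets C6′) ⇐ Corey–Bakshi–Shibata reduction ⇐ rhodium-catalysed asymmetric 1,4-addition to dienone 15 (sets C2′).
5. Rings: the only ring, the cyclohexene, is not closed in the route; it is carried over from 2,4,4-trimethylcyclohexenone 14, and its C4′=C5′ double bond is moved into place by the [2,3] shift. 32 ⇐ (E)-1,2-dichloroethene + two propyne units.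

Key step: step 28

Remark: carotenoid locants are used (C1 = carbinol carbon of the acyclic end, C2 its stereocentre, C3–C15 along the chain; C15′–C7′ run to ring carbon C6′; C2′ carries the hydroxyprenyl chain). TES = triethylsilyl, TBS = tert-butyldimethylsilyl, pin = pinacolato. Compound 14 and all named reagents are assumed to be commercial.

**Acyclic half (steps 1–12)**

Step 1
Reactants: 1 3-methylbut-2-en-1-ol (prenol)
Product: 2 (S)-(3,3-dimethyloxiran-2-yl)methanol
Conditions: Ti(OiPr)4 (10 mol %), L-(+)-diethyl tartrate (12 mol %), tBuOOH, 4 Å MS, CH2Cl2, −20 °C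
Reagents that add atoms: tert-butyl hydroperoxide, CC(C)(C)OO
Why: Sharpless asymmetric epoxidation of a primary allylic alcohol, in which the titanium–L-(+)-tartrate complex delivers oxygen to the alkene face that gives the (S)-epoxide.

Step 2
Reactants: 2 (S)-(3,3-dimethyloxiran-2-yl)methanol
Product: 3 (2R)-3-methyl-2-(prop-2-en-1-yl)butane-1,3-diol
Conditions: allylMgCl (3 equiv), CuI (15 mol %), THF, −40 to −10 °C; aq NH4Cl
Reagents that add atoms: allylmagnesium chloride, C=CC[Mg]Cl
Why: Copper-catalysed SN2 opening of a 2,3-epoxy alcohol by an allyl Grignard reagent, which can only attack the secondary epoxide carbon because the other one is fully substituted, so that inversion there turns the (S)-epoxide into the (R)-1,3-diol that carries the C2 stereocentre.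

Step 3
Reactants: 3 (2R)-2-allyl-3-methylbutane-1,3-diol
Product: 4 (2R)-3-methyl-2-(3-methylbut-2-en-1-yl)butane-1,3-diol
Conditions: 2-methylbut-2-ene (excess), second-generation Grubbs catalyst (3 mol %), CH2Cl2, 40 °C
Reagents that add atoms: 2-methylbut-2-ene, CC=C(C)C
Why: Olefin cross-metathesis of the terminal alkene with excess 2-methylbut-2-ene exchanges =CH2 for =CMe2 and so makes the prenyl group without touching the stereocentre or the free hydroxyls.

Step 4
Reactants: 4 (2R)-prenyl diol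
Product: 5 (2R)-3-methyl-2-(3-methylbut-2-en-1-yl)-1,3-bis(triethylsilyloxy)butane
Conditions: Et3SiOTf (2.5 equiv), 2,6-lutidine, CH2Cl2, −78 to 0 °C
Reagents that add atoms: triethylsilyl trifluoromethanesulfonate, CC[Si](CC)(CC)OS(=O)(=O)C(F)(F)F
Why: Silyl triflate/lutidine silylation is strong enough for the tertiary hydroxyl and gives a bis-ether whose primary and tertiary ends are told apart in the next step.

Step 5
Reactants: 5 (2R)-bis-TES ether
Product: 6 (2S)-5-methyl-2-[2-(triethylsilyloxy)propan-2-yl]hex-4-enal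
Conditions: (COCl)2, DMSO, CH2Cl2, −78 to −30 °C; then Et3N, to 0 °C
Reagents that add atoms: none
Why: Swern oxidation of a primary triethylsilyl ether, in which the activated sulfoxide cleaves the unhindered primary Si–O bond and oxidises that carbon directly to the aldehyde while the tertiary ether stays, the geometry at the stereocentre being kept (the descriptor changes only by priority).

Step 6
Reactants: 6 (2S)-α-branched aldehyde
Product: 7 ethyl (2E,4E,6R)-3,9-dimethyl-6-[2-(triethylsilyloxy)propan-2-yl]deca-2,4,8-trienoate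
Conditions: ethyl (E)-4-(diethoxyphosphoryl)-3-methylbut-2-enoate, nBuLi, DMPU, THF, −78 to 0 °C
Reagents that add atoms: ethyl (E)-4-(diethoxyphosphoryl)-3-methylbut-2-enoate, CCOC(=O)/C=C(\C)CP(=O)(OCC)OCC
Why: Horner–Wadsworth–Emmons olefination with the lithiated C5 phosphonate adds C4–C7, the new C3=C4 double bond being E by reversible addition of the stabilised anion and the C5=C6 double bond E from the dienoate geometry, while fast addition at −78 °C keeps the C2 stereocentre.

Step 7
Reactants: 7 ethyl trienoate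
Product: 8 (2E,4E,6R)-3,9-dimethyl-6-[2-(triethylsilyloxy)propan-2-yl]deca-2,4,8-trien-1-ol
Conditions: iBu2AlH (2.5 equiv), CH2Cl2, −78 °C; Rochelle salt
Reagents that add atoms: none
Why: iBu2AlH reduces the conjugated ester by 1,2-hydride delivery to the allylic alcohol and leaves the silyl ether and the alkenes alone.

Step 8
Reactants: 8 dienyl carbinol
Product: 9 (2E,4E,6R)-3,9-dimethyl-6-[2-(triethylsilyloxy)propan-2-yl]deca-2,4,8-trienal
Conditions: MnO2 (excess), CH2Cl2, rt
Reagents that add atoms: none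
Why: MnO2 oxidation is selective for the allylic alcohol and should give the dienal without double-bond isomerisation.

Step 9
Reactants: 9 dienal
Product: 10 ethyl (2E,4E,6E,8E,10R)-3,7,13-trimethyl-10-[2-(triethylsilyloxy)propan-2-yl]tetradeca-2,4,6,8,12-pentaenoate
Conditions: ethyl (E)-4-(diethoxyphosphoryl)-3-methylbut-2-enoate, nBuLi, DMPU, THF, −78 to 0 °C
Reagents that add atoms: ethyl (E)-4-(diethoxyphosphoryl)-3-methylbut-2-enoate, CCOC(=O)/C=C(\C)CP(=O)(OCC)OCC
Why: A second Horner–Wadsworth–Emmons homologation adds C8–C11 with E geometry at C7=C8 and C9=C10 for the same reasons as in step 6.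

Step 10
Reactants: 10 ethyl pentaenoate
Product: 11 (2E,4E,6E,8E,10R)-3,7,13-trimethyl-10-[2-(triethylsilyloxy)propan-2-yl]tetradeca-2,4,6,8,12-pentaen-1-ol
Conditions: iBu2AlH (2.5 equiv), CH2Cl2, −78 °C; Rochelle salt
Reagents that add atoms: none
Why: 1,2-Reduction of the conjugated ester by iBu2AlH as in step 7.

Step 11
Reactants: 11 tetraenyl carbinol
Product: 12 (2E,4E,6E,8E,10R)-3,7,13-trimethyl-10-[2-(triethylsilyloxy)propan-2-yl]tetradeca-2,4,6,8,12-pentaenal
Conditions: MnO2 (excess), CH2Cl2, rt, dark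
Reagents that add atoms: none
Why: Allylic oxidation with MnO2 as in step 8.

Step 12
Reactants: 12 tetraenal
Product: 13 (1E,3E,5E,7E,9E,11R)-1-iodo-4,8,14-trimethyl-11-[2-(triethylsilyloxy)propan-2-yl]pentadeca-1,3,5,7,9,13-hexaene
Conditions: CrCl2 (8 equiv), CHI3 (2 equiv), THF/dioxane 1:6, 0 °C to rt, dark
Reagents that add atoms: iodoform, IC(I)I
Why: Takai iodo-olefination, in which the gem-dichromium reagent from CHI3 adds to the aldehyde and eliminates to the (E)-iodoalkene, gives the E C11=C12 double bond and the C12 iodide.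

**Ring half (steps 13–24)**

Step 13
Reactants: 14 2,4,4-trimethylcyclohex-2-en-1-one
Product: 15 2,4,4-trimethylcyclohexa-2,5-dien-1-one
Conditions: DDQ (1.3 equiv), dioxane, reflux
Reagents that add atoms: none
Why: DDQ dehydrogenation of a 4,4-disubstituted cyclohexenone at the α′,β′ positions gives the cross-conjugated dienone, which cannot aromatise because C4 is quaternary.

Step 14
Reactants: 15 2,4,4-trimethylcyclohexa-2,5-dien-1-one
Product: 17 [(1R)-2,2,4-trimethyl-5-oxocyclohex-3-en-1-yl]acetaldehyde, via enol ether adduct 16 (not isolated)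
Conditions: (E)-2-(2-ethoxyethenyl)-4,4,5,5-tetramethyl-1,3,2-dioxaborolane (2.5 equiv), [Rh(OH)(cod)]2 (3 mol %), (S)-BINAP (7 mol %), KOH (0.3 equiv), dioxane/H2O 10:1, 50 °C; then 1 M HCl, THF, rt
Reagents that add atoms: (E)-2-(2-ethoxyethenyl)-4,4,5,5-tetramethyl-1,3,2-dioxaborolane, CCO/C=C/B1OC(C)(C)C(C)(C)O1; water, O
Why: Rhodium-catalysed asymmetric 1,4-addition of an alkenylboronate (the ethoxyvinyl group acting as a masked acetaldehyde enolate) goes to the unsubstituted enone arm because the α-methyl arm inserts far more slowly, (S)-BINAP fixes the face of insertion and thereby the C2′ stereocentre, and mild acid then unmasks the aldehyde.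

Step 15
Reactants: 17 (R)-keto aldehyde
Product: 18 (2E)-2-methyl-4-[(1R)-2,2,4-trimethyl-5-oxocyclohex-3-en-1-yl]but-2-enal
Conditions: Ph3P=C(CH3)CHO (1.3 equiv), toluene, 80 °C
Reagents that add atoms: 2-(triphenylphosphoranylidene)propanal, CC(C=O)=P(c1ccccc1)(c1ccccc1)c1ccccc1
Why: Wittig olefination with the stabilised formyl ylide reacts only with the aldehyde (the hindered enone is inert) and gives the (E)-trisubstituted enal under thermodynamic control.

Step 16
Reactants: 18 (R)-enone enal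
Product: 19 (1R,5R)-5-[(2E)-4-hydroxy-3-methylbut-2-en-1-yl]-2,4,4-trimethylcyclohex-2-en-1-ol
Conditions: (S)-2-methyl-CBS-oxazaborolidine (0.3 equiv), catecholborane (3 equiv), toluene, −78 °C; then MeOH, aq NaOH
Reagents that add atoms: none
Why: Corey–Bakshi–Shibata reduction with catecholborane reduces the enal to the primary allylic alcohol and the ring enone by 1,2-addition, the (S)-oxazaborolidine treating the 2-methylalkenyl arm as the large group so that hydride goes to the face that gives the (R)-carbinol, trans to the C2′ side chain.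

Step 17
Reactants: 19 (1R,5R)-diol
Product: 20 (1R,5R)-5-[(2E)-4-(tert-butyldimethylsilyloxy)-3-methylbut-2-en-1-yl]-2,4,4-trimethylcyclohex-2-en-1-ol
Conditions: tBuMe2SiCl (1.05 equiv), imidazole, CH2Cl2, −10 °C
Reagents that add atoms: tert-butyldimethylsilyl chloride, CC(C)(C)[Si](C)(C)Cl
Why: Silylation with one equivalent of silyl chloride picks the unhindered primary allylic hydroxyl over the ring secondary one on steric grounds.

Step 18
Reactants: 20 (1R,5R)-ring carbinol TBS ether
Product: 21 tributyl({(1R,5R)-5-[(2E)-4-(tert-butyldimethylsilyloxy)-3-methylbut-2-en-1-yl]-2,4,4-trimethylcyclohex-2-en-1-yl}oxymethyl)stannane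
Conditions: KH, Bu3SnCH2I, 18-crown-6 (cat.), THF, 0 °C to rt
Reagents that add atoms: tributyl(iodomethyl)stannane, CCCC[Sn](CCCC)(CCCC)CI
Why: Williamson etherification of the potassium alkoxide with the reactive iodomethylstannane installs the tin handle for the [2,3] shift with retention at the carbinol carbon.

Step 19
Reactants: 21 stannylmethyl ether
Product: 23 {(1R,5S)-5-[(2E)-4-(tert-butyldimethylsilyloxy)-3-methylbut-2-en-1-yl]-2,6,6-trimethylcyclohex-2-en-1-yl}methanol, via alkoxymethyllithium 22 (not isolated)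
Conditions: nBuLi (1.5 equiv), THF, −78 to −20 °C; then H2O
Reagents that add atoms: none
Why: Still–Wittig [2,3]-sigmatropic rearrangement, in which tin–lithium exchange gives an α-alkoxymethyllithium that migrates suprafacially from the pseudoaxial oxygen to C6′ on the same ring face, sets the C6′ stereocentre trans to the C2′ side chain and moves the double bond to C4′=C5′.

Step 20
Reactants: 23 (1R,5S)-ring methanol
Product: 24 (1R,5S)-5-[(2E)-4-(tert-butyldimethylsilyloxy)-3-methylbut-2-en-1-yl]-2,6,6-trimethylcyclohex-2-ene-1-carbaldehyde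
Conditions: Dess–Martin periodinane, NaHCO3, CH2Cl2, 0 °C
Reagents that add atoms: none
Why: Buffered Dess–Martin oxidation gives the α-branched β,γ-unsaturated aldehyde under neutral conditions that avoid epimerisation at C6′ and conjugation of the ring double bond.

Step 21
Reactants: 24 (1R,5S)-ring aldehyde
Product: 25 ethyl (2E,4E)-5-{(1R,5S)-5-[(2E)-4-(tert-butyldimethylsilyloxy)-3-methylbut-2-en-1-yl]-2,6,6-trimethylcyclohex-2-en-1-yl}-3-methylpenta-2,4-dienoate
Conditions: ethyl (E)-4-(diethoxyphosphoryl)-3-methylbut-2-enoate, nBuLi, DMPU, THF, −78 °C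
Reagents that add atoms: ethyl (E)-4-(diethoxyphosphoryl)-3-methylbut-2-enoate, CCOC(=O)/C=C(\C)CP(=O)(OCC)OCC
Why: Horner–Wadsworth–Emmons olefination at −78 °C, where addition to the aldehyde should outrun deprotonation at C6′, adds C8′–C11′ with E geometry at C7′=C8′ and C9′=C10′.

Step 22
Reactants: 25 ring dienoate
Product: 26 (2E,4E)-5-{(1R,5S)-5-[(2E)-4-(tert-butyldimethylsilyloxy)-3-methylbut-2-en-1-yl]-2,6,6-trimethylcyclohex-2-en-1-yl}-3-methylpenta-2,4-dien-1-ol
Conditions: iBu2AlH (2.5 equiv), CH2Cl2, −78 °C; Rochelle salt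
Reagents that add atoms: none
Why: 1,2-Reduction of the conjugated ester by iBu2AlH, which leaves the silyl ether and the stereocentres alone.

Step 23
Reactants: 26 ring dienol
Product: 27 (2E,4E)-5-{(1R,5S)-5-[(2E)-4-(tert-butyldimethylsilyloxy)-3-methylbut-2-en-1-yl]-2,6,6-trimethylcyclohex-2-en-1-yl}-3-methylpenta-2,4-dienal
Conditions: MnO2 (excess), CH2Cl2, rt, dark
Reagents that add atoms: none
Why: MnO2 oxidation is selective for the allylic alcohol and keeps the diene geometry.

Step 24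
Reactants: 27 ring dienal
Product: 28 (1E,3E,5E)-1-iodo-4-methyl-6-{(1R,5S)-5-[(2E)-4-(tert-butyldimethylsilyloxy)-3-methylbut-2-en-1-yl]-2,6,6-trimethylcyclohex-2-en-1-yl}hexa-1,3,5-triene
Conditions: CrCl2 (8 equiv), CHI3 (2 equiv), THF/dioxane 1:6, 0 °C to rt, dark
Reagents that add atoms: iodoform, IC(I)I
Why: Takai iodo-olefination as in step 12 gives the E C11′=C12′ double bond and the C12′ iodide.

**C8 linchpin (steps 25–27)**

Step 25
Reactants: 29 (E)-1,2-dichloroethene
Product: 30 (E)-1-chloropent-1-en-3-yne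
Conditions: propyne (1 equiv), 29 (5 equiv), Pd(PPh3)4 (3 mol %), CuI (6 mol %), nBuNH2, Et2O, 0 °C to rt
Reagents that add atoms: propyne, CC#C
Why: Sonogashira coupling of (E)-1,2-dichloroethene used in excess stops after one chloride and retains the E geometry.

Step 26
Reactants: 30 (E)-1-chloropent-1-en-3-yne
Product: 31 2-[(2Z,4E)-5-chloropenta-2,4-dien-2-yl]-4,4,5,5-tetramethyl-1,3,2-dioxaborolane (boron trans to the chain)
Conditions: pinacolborane (1.05 equiv), Cp2Zr(H)Cl (10 mol %), Et3N (10 mol %), neat, 50 °C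
Reagents that add atoms: pinacolborane, CC1(C)OBOC1(C)C
Why: Zirconium-catalysed hydroboration of the internal alkyne (syn addition through the alkenylzirconocene, boron on the less hindered methyl-bearing carbon) sets the geometry with boron trans to the chain, and the alkenyl chloride is inert.

Step 27
Reactants: 31 chlorodienyl pinacol boronate
Product: 32 4,4,5,5-tetramethyl-2-[(2Z,4E)-octa-2,4-dien-6-yn-2-yl]-1,3,2-dioxaborolane
Conditions: propyne (excess), PdCl2(PhCN)2 (5 mol %), CuI (10 mol %), piperidine, rt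
Reagents that add atoms: propyne, CC#C
Why: Sonogashira coupling of the activated 1-chloro-1,3-diene with propyne, under amine conditions that do not activate the pinacol boronate, completes the linchpin with retention of geometry.

**Union and release (steps 28–29)**

Step 28
Reactants: 32 boryl dienyne linchpin, 28 ring-half trienyl iodide, 13 acyclic-half tetraenyl iodide
Product: 36 1-O-triethylsilyl 4″-O-tert-butyldimethylsilyl bis-ether of 37 (all-E; 2R 2′S 6′R), via alkenylzirconocene 33 (not isolated), via alkenylzinc chloride 34 (not isolated), via C29 pinacol boronate 35 (not isolated)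
Conditions: 32 (1.05 equiv), Cp2Zr(H)Cl (1.05 equiv), THF, 0 °C to rt, dark; ZnCl2 (1.1 equiv), 0 °C; 28 (1.0 equiv), Pd(PPh3)4 (5 mol %), rt; then 13 (1.15 equiv), Pd(OAc)2/SPhos (5 mol %), degassed 3 M aq NaOH, rt, dark, argon
Reagents that add atoms: none
Why: Cp2Zr(H)Cl adds syn across the methyl-substituted alkyne of 32 with zirconium on the methyl-bearing carbon, transmetalation to zinc and palladium-catalysed Negishi coupling with iodide 28 form the C12′–C13′ bond with retention at both sp2 carbons, and after addition of aqueous NaOH the so far untouched pinacol boronate of 35 undergoes Suzuki–Miyaura coupling with iodide 13 to form the C12–C13 bond that joins the C29 and C21 pieces. The closest known reaction types are the hydrozirconation/Negishi coupling of enynes with alkenyl iodides and the sequential use of hetero-bimetallic diene linchpins (tin or zinc first, boron second) in polyene synthesis. No ring is closed. No sp3 stereocentre is formed and the three existing ones are remote; the only new stereo-element, the E geometry of C13′=C14′, follows from the syn hydrometalation, and all other double bonds are carried over with retention. The step needs regioselective hydrozirconation (secured by the methyl versus dienyl difference at the alkyne), chemoselectivity for the alkyne over the borylated diene (secured by one equivalent of hydride at 0 °C and the trisubstituted borylated alkene) and orthogonality of the two metals (the boronate does not transmetalate without base, so the order of addition fixes which half goes to which end).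

Step 29
Reactants: 36 bis-silyl ether
Product: 37 (2R,2′S,6′R)-2-(3-methylbut-2-en-1-yl)-2′-[(2E)-4-hydroxy-3-methylbut-2-en-1-yl]-3,4-didehydro-1,2-dihydro-ψ,ε-caroten-1-ol (all-E; the target)
Conditions: Bu4NF, AcOH (buffer), THF, 0 °C to rt, dark, argon
Reagents that add atoms: none
Why: Fluoride-mediated desilylation (formation of the strong Si–F bond) cleaves both the primary TBS and the tertiary TES ether under buffered conditions that should leave the polyene and the three stereocentres untouched.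

**Compound list**

1 | 3-methylbut-2-en-1-ol | CC(C)=CCO | starting material
2 | (S)-(3,3-dimethyloxiran-2-yl)methanol | OC[C@@H]1OC1(C)C | intermediate
3 | (2R)-3-methyl-2-(prop-2-en-1-yl)butane-1,3-diol | OC[C@@H](CC=C)C(C)(C)O | intermediate
4 | (2R)-3-methyl-2-(3-methylbut-2-en-1-yl)butane-1,3-diol | OC[C@@H](CC=C(C)C)C(C)(C)O | intermediate
5 | (2R)-3-methyl-2-(3-methylbut-2-en-1-yl)-1,3-bis(triethylsilyloxy)butane | CC[Si](CC)(CC)OC[C@@H](CC=C(C)C)C(C)(C)O[Si](CC)(CC)CC | intermediate
6 | (2S)-5-methyl-2-[2-(triethylsilyloxy)propan-2-yl]hex-4-enal | O=C[C@@H](CC=C(C)C)C(C)(C)O[Si](CC)(CC)CC | intermediate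
7 | ethyl (2E,4E,6R)-3,9-dimethyl-6-[2-(triethylsilyloxy)propan-2-yl]deca-2,4,8-trienoate | CC(C)=CC[C@H](/C=C/C(C)=C/C(=O)OCC)C(C)(C)O[Si](CC)(CC)CC | intermediate
8 | (2E,4E,6R)-3,9-dimethyl-6-[2-(triethylsilyloxy)propan-2-yl]deca-2,4,8-trien-1-ol | CC(C)=CC[C@H](/C=C/C(C)=C/CO)C(C)(C)O[Si](CC)(CC)CC | intermediate
9 | (2E,4E,6R)-3,9-dimethyl-6-[2-(triethylsilyloxy)propan-2-yl]deca-2,4,8-trienal | CC(C)=CC[C@H](/C=C/C(C)=C/C=O)C(C)(C)O[Si](CC)(CC)CC | intermediate
10 | ethyl (2E,4E,6E,8E,10R)-3,7,13-trimethyl-10-[2-(triethylsilyloxy)propan-2-yl]tetradeca-2,4,6,8,12-pentaenoate | CC(C)=CC[C@H](/C=C/C(C)=C/C=C/C(C)=C/C(=O)OCC)C(C)(C)O[Si](CC)(CC)CC | intermediate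
11 | (2E,4E,6E,8E,10R)-3,7,13-trimethyl-10-[2-(triethylsilyloxy)propan-2-yl]tetradeca-2,4,6,8,12-pentaen-1-ol | CC(C)=CC[C@H](/C=C/C(C)=C/C=C/C(C)=C/CO)C(C)(C)O[Si](CC)(CC)CC | intermediate
12 | (2E,4E,6E,8E,10R)-3,7,13-trimethyl-10-[2-(triethylsilyloxy)propan-2-yl]tetradeca-2,4,6,8,12-pentaenal | CC(C)=CC[C@H](/C=C/C(C)=C/C=C/C(C)=C/C=O)C(C)(C)O[Si](CC)(CC)CC | intermediate
13 | (1E,3E,5E,7E,9E,11R)-1-iodo-4,8,14-trimethyl-11-[2-(triethylsilyloxy)propan-2-yl]pentadeca-1,3,5,7,9,13-hexaene | CC(C)=CC[C@H](/C=C/C(C)=C/C=C/C(C)=C/C=C/I)C(C)(C)O[Si](CC)(CC)CC | intermediate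
14 | 2,4,4-trimethylcyclohex-2-en-1-one | CC1=CC(C)(C)CCC1=O | starting material
15 | 2,4,4-trimethylcyclohexa-2,5-dien-1-one | CC1=CC(C)(C)C=CC1=O | intermediate
16 | (5S)-5-[(E)-2-ethoxyethenyl]-2,4,4-trimethylcyclohex-2-en-1-one | C1=C(C)C(=O)C[C@@H](/C=C/OCC)C1(C)C | intermediate (not isolated)
17 | [(1R)-2,2,4-trimethyl-5-oxocyclohex-3-en-1-yl]acetaldehyde | C1=C(C)C(=O)C[C@@H](CC=O)C1(C)C | intermediate
18 | (2E)-2-methyl-4-[(1R)-2,2,4-trimethyl-5-oxocyclohex-3-en-1-yl]but-2-enal | C1=C(C)C(=O)C[C@@H](C/C=C(\C)C=O)C1(C)C | intermediate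
19 | (1R,5R)-5-[(2E)-4-hydroxy-3-methylbut-2-en-1-yl]-2,4,4-trimethylcyclohex-2-en-1-ol | C1=C(C)[C@H](O)C[C@@H](C/C=C(\C)CO)C1(C)C | intermediate
20 | (1R,5R)-5-[(2E)-4-(tert-butyldimethylsilyloxy)-3-methylbut-2-en-1-yl]-2,4,4-trimethylcyclohex-2-en-1-ol | C1=C(C)[C@H](O)C[C@@H](C/C=C(\C)CO[Si](C)(C)C(C)(C)C)C1(C)C | intermediate
21 | tributyl({(1R,5R)-5-[(2E)-4-(tert-butyldimethylsilyloxy)-3-methylbut-2-en-1-yl]-2,4,4-trimethylcyclohex-2-en-1-yl}oxymethyl)stannane | C1=C(C)[C@H](OC[Sn](CCCC)(CCCC)CCCC)C[C@@H](C/C=C(\C)CO[Si](C)(C)C(C)(C)C)C1(C)C | intermediate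
22 | ({(1R,5R)-5-[(2E)-4-(tert-butyldimethylsilyloxy)-3-methylbut-2-en-1-yl]-2,4,4-trimethylcyclohex-2-en-1-yl}oxymethyl)lithium | C1=C(C)[C@H](OC[Li])C[C@@H](C/C=C(\C)CO[Si](C)(C)C(C)(C)C)C1(C)C | intermediate (not isolated)
23 | {(1R,5S)-5-[(2E)-4-(tert-butyldimethylsilyloxy)-3-methylbut-2-en-1-yl]-2,6,6-trimethylcyclohex-2-en-1-yl}methanol | OC[C@@H]1C(C)=CC[C@@H](C/C=C(\C)CO[Si](C)(C)C(C)(C)C)C1(C)C | intermediate
24 | (1R,5S)-5-[(2E)-4-(tert-butyldimethylsilyloxy)-3-methylbut-2-en-1-yl]-2,6,6-trimethylcyclohex-2-ene-1-carbaldehyde | O=C[C@@H]1C(C)=CC[C@@H](C/C=C(\C)CO[Si](C)(C)C(C)(C)C)C1(C)C | intermediate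
25 | ethyl (2E,4E)-5-{(1R,5S)-5-[(2E)-4-(tert-butyldimethylsilyloxy)-3-methylbut-2-en-1-yl]-2,6,6-trimethylcyclohex-2-en-1-yl}-3-methylpenta-2,4-dienoate | CCOC(=O)/C=C(C)/C=C/[C@@H]1C(C)=CC[C@@H](C/C=C(\C)CO[Si](C)(C)C(C)(C)C)C1(C)C | intermediate
26 | (2E,4E)-5-{(1R,5S)-5-[(2E)-4-(tert-butyldimethylsilyloxy)-3-methylbut-2-en-1-yl]-2,6,6-trimethylcyclohex-2-en-1-yl}-3-methylpenta-2,4-dien-1-ol | OC/C=C(C)/C=C/[C@@H]1C(C)=CC[C@@H](C/C=C(\C)CO[Si](C)(C)C(C)(C)C)C1(C)C | intermediate
27 | (2E,4E)-5-{(1R,5S)-5-[(2E)-4-(tert-butyldimethylsilyloxy)-3-methylbut-2-en-1-yl]-2,6,6-trimethylcyclohex-2-en-1-yl}-3-methylpenta-2,4-dienal | O=C/C=C(C)/C=C/[C@@H]1C(C)=CC[C@@H](C/C=C(\C)CO[Si](C)(C)C(C)(C)C)C1(C)C | intermediate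
28 | (1E,3E,5E)-1-iodo-4-methyl-6-{(1R,5S)-5-[(2E)-4-(tert-butyldimethylsilyloxy)-3-methylbut-2-en-1-yl]-2,6,6-trimethylcyclohex-2-en-1-yl}hexa-1,3,5-triene | I/C=C/C=C(C)/C=C/[C@@H]1C(C)=CC[C@@H](C/C=C(\C)CO[Si](C)(C)C(C)(C)C)C1(C)C | intermediate
29 | (E)-1,2-dichloroethene | Cl/C=C/Cl | starting material
30 | (E)-1-chloropent-1-en-3-yne | Cl/C=C/C#CC | intermediate
31 | 2-[(2Z,4E)-5-chloropenta-2,4-dien-2-yl]-4,4,5,5-tetramethyl-1,3,2-dioxaborolane | Cl/C=C/C=C(\C)B1OC(C)(C)C(C)(C)O1 | intermediate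
32 | 4,4,5,5-tetramethyl-2-[(2Z,4E)-octa-2,4-dien-6-yn-2-yl]-1,3,2-dioxaborolane | CC#C/C=C/C=C(\C)B1OC(C)(C)C(C)(C)O1 | intermediate
33 | chlorobis(cyclopentadienyl)[(2E,4E,6Z)-7-(4,4,5,5-tetramethyl-1,3,2-dioxaborolan-2-yl)octa-2,4,6-trien-2-yl]zirconium | C1=CC(C=C1)[Zr](Cl)(C1C=CC=C1)/C(C)=C/C=C/C=C(\C)B1OC(C)(C)C(C)(C)O1 | intermediate (not isolated)
34 | chloro[(2E,4E,6Z)-7-(4,4,5,5-tetramethyl-1,3,2-dioxaborolan-2-yl)octa-2,4,6-trien-2-yl]zinc | Cl[Zn]/C(C)=C/C=C/C=C(\C)B1OC(C)(C)C(C)(C)O1 | intermediate (not isolated)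
35 | 2-{(2Z,4E,6E,8E,10E,12E)-7,11-dimethyl-13-[(1R,5S)-5-[(2E)-4-(tert-butyldimethylsilyloxy)-3-methylbut-2-en-1-yl]-2,6,6-trimethylcyclohex-2-en-1-yl]trideca-2,4,6,8,10,12-hexaen-2-yl}-4,4,5,5-tetramethyl-1,3,2-dioxaborolane | CC1(C)OB(OC1(C)C)/C(C)=C/C=C/C=C(C)/C=C/C=C(C)/C=C/[C@@H]1C(C)=CC[C@@H](C/C=C(\C)CO[Si](C)(C)C(C)(C)C)C1(C)C | intermediate (not isolated)
36 | 1-O-triethylsilyl 4″-O-tert-butyldimethylsilyl bis-ether of 37 (all-E; 2R,2′S,6′R) | CC(C)=CC[C@H](/C=C/C(C)=C/C=C/C(C)=C/C=C/C(C)=C/C=C/C=C(C)/C=C/C=C(C)/C=C/[C@@H]1C(C)=CC[C@@H](C/C=C(\C)CO[Si](C)(C)C(C)(C)C)C1(C)C)C(C)(C)O[Si](CC)(CC)CC | intermediate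
37 | (2R,2′S,6′R)-2-(3-methylbut-2-en-1-yl)-2′-[(2E)-4-hydroxy-3-methylbut-2-en-1-yl]-3,4-didehydro-1,2-dihydro-ψ,ε-caroten-1-ol (all-E) | CC(C)=CC[C@H](/C=C/C(C)=C/C=C/C(C)=C/C=C/C(C)=C/C=C/C=C(C)/C=C/C=C(C)/C=C/[C@@H]1C(C)=CC[C@@H](C/C=C(\C)CO)C1(C)C)C(C)(C)O | target

**Step count and risks**

Total steps: 29. Longest linear sequence: 14 steps (steps 1–12, 28, 29; the ring branch 13–24, 28, 29 is equally long).

Steps most likely to fail:

1. Step 28 (three-component union). What may go wrong is loss of chemoselectivity in the hydrozirconation: hydride adding to the borylated diene, or zirconium ending up on the carbon next to the diene. A second failure mode is interference of the zirconium and zinc salts with the aqueous Suzuki–Miyaura stage, leading to slow transmetalation and E/Z erosion of the polyenyl iodide. Fallback, from 32, 28 and 13, back at 36: the two couplings are run in two pots in the reverse order. Suzuki–Miyaura coupling of 32 with 28 (Pd(PPh3)4, aq NaOH, THF, rt) gives, after isolation, the boron-free C29 pentaenyne F1. F1 is hydrozirconated with a small excess of Cp2Zr(H)Cl, which can now be used to equilibrate the regioisomers towards the methyl-bearing carbon, to give the alkenylzirconocene F2. After ZnCl2, F2 is coupled with 13 under Pd(PPh3)4 (Negishi coupling) to give 36. The C12–C13 bond is still the one that joins the two large pieces.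

2. Step 14 (asymmetric 1,4-addition). What may go wrong is slow insertion at the β-carbon next to the quaternary centre, so that protodeboronation of the boronate wins, or insufficient enantioface control on the cross-conjugated dienone. Fallback, from 15, back at 19: Hosomi–Sakurai conjugate allylation of 15 (allyltrimethylsilane, TiCl4, CH2Cl2, −78 °C) gives racemic 5-allyl-2,4,4-trimethylcyclohex-2-en-1-one F3. The reagent-controlled reduction of step 16 ((S)-2-methyl-CBS-oxazaborolidine, catecholborane) then makes the (1R)-carbinol from both enantiomers, that is two diastereomers separable on silica: the wanted trans alcohol (1R,5R)-5-allyl-2,4,4-trimethylcyclohex-2-en-1-ol F4 and the cis alcohol (1R,5S)-5-allyl-2,4,4-trimethylcyclohex-2-en-1-ol F5, which is set aside. Cross-metathesis of F4 with methacrolein (second-generation Hoveyda–Grubbs catalyst, CH2Cl2, 40 °C) gives the (E)-enal (2E)-4-[(1R,5R)-5-hydroxy-2,2,4-trimethylcyclohex-3-en-1-yl]-2-methylbut-2-enal F6, and NaBH4/CeCl3·7H2O reduction gives 19.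

3. Step 16 (ring carbinol). What may go wrong is poor facial selectivity, because the inherent preference of the 5-substituted cyclohexenone for axial hydride delivery (cis alcohol) works against the catalyst-controlled trans outcome. Fallback, from 18, back at 20: Luche reduction (NaBH4, CeCl3·7H2O, MeOH, −78 °C) follows the substrate bias and gives the cis diol (1S,5R)-5-[(2E)-4-hydroxy-3-methylbut-2-en-1-yl]-2,4,4-trimethylcyclohex-2-en-1-ol F7. Selective silylation as in step 17 gives the cis silyl ether (1S,5R)-5-[(2E)-4-(tert-butyldimethylsilyloxy)-3-methylbut-2-en-1-yl]-2,4,4-trimethylcyclohex-2-en-1-ol F8. Mitsunobu inversion with 4-nitrobenzoic acid (PPh3, diisopropyl azodicarboxylate, THF) gives the trans ester (1R,5R)-5-[(2E)-4-(tert-butyldimethylsilyloxy)-3-methylbut-2-en-1-yl]-2,4,4-trimethylcyclohex-2-en-1-yl 4-nitrobenzoate F9, and methanolysis (K2CO3, MeOH) gives 20.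

**Further compounds**

F1 | step 28 | (1E,3E,5E,7E,9E)-3,7-dimethyl-1-{(1R,5S)-5-[(2E)-4-(tert-butyldimethylsilyloxy)-3-methylbut-2-en-1-yl]-2,6,6-trimethylcyclohex-2-en-1-yl}trideca-1,3,5,7,9-pentaen-11-yne | CC#C/C=C/C=C(C)/C=C/C=C(C)/C=C/[C@@H]1C(C)=CC[C@@H](C/C=C(\C)CO[Si](C)(C)C(C)(C)C)C1(C)C
F2 | step 28 | chlorobis(cyclopentadienyl){(2E,4E,6E,8E,10E,12E)-7,11-dimethyl-13-[(1R,5S)-5-[(2E)-4-(tert-butyldimethylsilyloxy)-3-methylbut-2-en-1-yl]-2,6,6-trimethylcyclohex-2-en-1-yl]trideca-2,4,6,8,10,12-hexaen-2-yl}zirconium | C1=CC(C=C1)[Zr](Cl)(C1C=CC=C1)/C(C)=C/C=C/C=C(C)/C=C/C=C(C)/C=C/[C@@H]1C(C)=CC[C@@H](C/C=C(\C)CO[Si](C)(C)C(C)(C)C)C1(C)C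
F3 | step 14 | rac-5-allyl-2,4,4-trimethylcyclohex-2-en-1-one | C=CCC1CC(=O)C(C)=CC1(C)C
F4 | step 14 | (1R,5R)-5-allyl-2,4,4-trimethylcyclohex-2-en-1-ol | C1=C(C)[C@H](O)C[C@@H](CC=C)C1(C)C
F5 | step 14 | (1R,5S)-5-allyl-2,4,4-trimethylcyclohex-2-en-1-ol | C1=C(C)[C@H](O)C[C@H](CC=C)C1(C)C
F6 | step 14 | (2E)-4-[(1R,5R)-5-hydroxy-2,2,4-trimethylcyclohex-3-en-1-yl]-2-methylbut-2-enal | C1=C(C)[C@H](O)C[C@@H](C/C=C(\C)C=O)C1(C)C
F7 | step 16 | (1S,5R)-5-[(2E)-4-hydroxy-3-methylbut-2-en-1-yl]-2,4,4-trimethylcyclohex-2-en-1-ol | C1=C(C)[C@@H](O)C[C@@H](C/C=C(\C)CO)C1(C)C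
F8 | step 16 | (1S,5R)-5-[(2E)-4-(tert-butyldimethylsilyloxy)-3-methylbut-2-en-1-yl]-2,4,4-trimethylcyclohex-2-en-1-ol | C1=C(C)[C@@H](O)C[C@@H](C/C=C(\C)CO[Si](C)(C)C(C)(C)C)C1(C)C
F9 | step 16 | (1R,5R)-5-[(2E)-4-(tert-butyldimethylsilyloxy)-3-methylbut-2-en-1-yl]-2,4,4-trimethylcyclohex-2-en-1-yl 4-nitrobenzoate | C1=C(C)[C@H](OC(=O)c2ccc(cc2)[N+](=O)[O-])C[C@@H](C/C=C(\C)CO[Si](C)(C)C(C)(C)C)C1(C)C
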